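**Strategy.** Ring numbering: C4 bears CO2H, C5 CH2OAc, C6/C7 are the methylenes, C8 is CHMe, C9 quaternary. The carbocycle is closed by joining C5 to C6. The route exploits that the C4=C5 alkene, with cis CO2H and CH2OAc, is a ring-opened butenolide: as a tetronic acid enol phosphate, C5 becomes an sp2 electrophile of fixed geometry. C6 is made nucleophilic by 9-BBN hydroboration of a terminal vinyl group, and one intramolecular B-alkyl Suzuki–Miyaura coupling closes the ten-membered triene ring. The precursor is an open-chain (Z,E)-dienyl tetronate phosphate; its C8 and C9 stereocentres come from a chirality-transferring Claisen rearrangement.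

Key step: step 13

Remarks: C10=C1 is the E alkene and C2=C3 the Z alkene of the ring. 3-(Bromomethyl)furan is assumed to be purchasable (otherwise one step from furan-3-ylmethanol).

**Step 1**
Reactants: 1 trimethyl(prop-1-yn-1-yl)silane; 2 3-(bromomethyl)furan
Product: 4 [4-(furan-3-yl)but-1-yn-1-yl]trimethylsilane, via lithiated silylpropyne 3 (not isolated)
Conditions: n-BuLi, THF, −78 °C; then 2, −78 → 0 °C
Reagents that add atoms: none
Why: Propargylic lithiation of 1 gives the ambident anion 3, which should be alkylated at its CH2 terminus by the reactive furylmethyl bromide (propargyl anion alkylation), the silyl group shielding the other terminus.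

**Step 2**
Reactants: 4
Product: 5 3-(but-3-yn-1-yl)furan
Conditions: K2CO3, MeOH, rt
Reagents that add atoms: none
Why: Base-catalysed methanolysis of the C(sp)–Si bond (protodesilylation) should free the terminal alkyne without touching the furan.

**Step 3**
Reactants: 5; 6 3-(trimethylsilyl)prop-2-ynal
Product: 8 rac-(4E)-7-(furan-3-yl)-5-methyl-1-(trimethylsilyl)hept-4-en-1-yn-3-ol, via alkenylalane 7 (not isolated)
Conditions: Me3Al, Cp2ZrCl2 (cat.), CH2Cl2, 0 °C → rt; excess Me3Al removed in vacuo; then 6, CH2Cl2, −78 → 0 °C; aq. NH4Cl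
Reagents that add atoms: trimethylaluminium, C[Al](C)C
Why: Negishi carboalumination adds methyl and aluminium syn across the alkyne (methyl internal), fixing the E trisubstituted alkene, and alkenylalane 7 should transfer its alkenyl group to the aldehyde; the carbinol centre forms racemic and is reset in steps 4 and 5.

**Step 4**
Reactants: 8
Product: 9 (4E)-7-(furan-3-yl)-5-methyl-1-(trimethylsilyl)hept-4-en-1-yn-3-one
Conditions: MnO2, CH2Cl2, rt
Reagents that add atoms: none
Why: MnO2 should oxidise the doubly activated (allylic and propargylic) alcohol selectively to the cross-conjugated ynenone.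

**Step 5**
Reactants: 9
Product: 10 (3R,4E)-7-(furan-3-yl)-5-methyl-1-(trimethylsilyl)hept-4-en-1-yn-3-ol
Conditions: (R)-Alpine-Borane, THF (concentrated), rt; then HOCH2CH2NH2, Et2O
Reagents that add atoms: none
Why: Midland reduction: hydride is delivered from the pinanyl group through a boat-like six-membered transition state with the slim alkynyl group in the hindered position, so the (R)-reagent should give the (R)-carbinol, as it does with simple 1-alkyn-3-ones.

**Step 6**
Reactants: 10; 11 allyl bromide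
Product: 12 trimethyl[(3R,4E)-7-(furan-3-yl)-5-methyl-3-(prop-2-en-1-yloxy)hept-4-en-1-yn-1-yl]silane
Conditions: NaH, Bu4NI (cat.), THF, 0 °C; then 11, 0 °C → rt
Reagents that add atoms: none
Why: Williamson etherification of the sodium alkoxide; the stereocentre is not touched.

**Step 7**
Reactants: 12
Product: 14 (2S,3R,4E)-3-[2-(furan-3-yl)ethyl]-2,3-dimethyl-7-(trimethylsilyl)hept-4-en-6-ynal, via propenyl ether 13 (not isolated)
Conditions: [IrCl(C8H14)2]2 (cat.), PCy3, NaBPh4, CH2Cl2/acetone, rt; then PPh3, ClCH2CH2Cl, 80 °C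
Reagents that add atoms: none
Why: Iridium-catalysed isomerisation of the unsubstituted allyl group should give the (E)-propenyl ether 13, whose chair [3,3] shift (isomerisation–Claisen rearrangement) has the propenyl methyl and the alkynyl group equatorial, the latter enforced by the 1,3-diaxial clash with the C9 methyl, so that the carbinol chirality sets C8, C9 and the E alkene together.

**Step 8**
Reactants: 14
Product: 16 (3E,5R,6R)-5-[2-(furan-3-yl)ethyl]-5,6-dimethylocta-3,7-dien-1-yne, via silyl dienyne 15 (not isolated)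
Conditions: Ph3PCH3Br, KOtBu, THF, 0 °C; then MeOH, K2CO3, rt
Reagents that add atoms: methyltriphenylphosphonium bromide, C[P+](c1ccccc1)(c1ccccc1)c1ccccc1.[Br-]
Why: Wittig methylenation of the hindered, slowly enolising aldehyde should keep the C8 centre, and methanolysis of the alkynylsilane in the same flask frees the terminal alkyne.

**Step 9**
Reactants: 17 tetronic acid
Product: 18 4-hydroxy-3-iodofuran-2(5H)-one
Conditions: N-iodosuccinimide, MeCN, 0 °C → rt
Reagents that add atoms: N-iodosuccinimide, O=C1CCC(=O)N1I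
Why: Electrophilic iodination at the nucleophilic C3 of the enolised 1,3-dicarbonyl system.

**Step 10**
Reactants: 18
Product: 19 diethyl (4-iodo-5-oxo-2,5-dihydrofuran-3-yl) phosphate
Conditions: ClP(O)(OEt)2, iPr2NEt, CH2Cl2, 0 °C
Reagents that add atoms: diethyl chlorophosphate, CCOP(=O)(Cl)OCC
Why: O-Phosphorylation of the acidic enol should give the vinylogous acyl phosphate, a coupling handle that stays inert in steps 11 and 12.

**Step 11**
Reactants: 16; 19
Product: 20 diethyl {4-[(3E,5R,6R)-5-[2-(furan-3-yl)ethyl]-5,6-dimethylocta-3,7-dien-1-yn-1-yl]-5-oxo-2,5-dihydrofuran-3-yl} phosphate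
Conditions: Pd(PPh3)4 (cat.), CuI (cat.), iPr2NEt, THF, rt
Reagents that add atoms: none
Why: Sonogashira coupling; zerovalent palladium inserts far faster into the C–I bond than into the enol phosphate C–O bond, so only the α-carbon of the butenolide should react.

**Step 12**
Reactants: 20
Product: 21 diethyl {4-[(1Z,3E,5R,6R)-5-[2-(furan-3-yl)ethyl]-5,6-dimethylocta-1,3,7-trien-1-yl]-5-oxo-2,5-dihydrofuran-3-yl} phosphate
Conditions: Zn activated with Cu(OAc)2 and AgNO3, MeOH/H2O, rt
Reagents that add atoms: none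
Why: cis-Semi-reduction of the conjugated, hence activated, alkyne on activated zinc in a protic medium should give the Z alkene and leave the isolated vinyl group and the other alkenes alone.

**Step 13**
Reactants: 21
Product: 23 (6R,7S,8E,10Z)-7-[2-(furan-3-yl)ethyl]-6,7-dimethyl-4,5,6,7-tetrahydrocyclodeca[c]furan-1(3H)-one, via alkylborane 22 (not isolated)
Conditions: 9-BBN, THF, 0 °C → rt; then slow addition to Pd(dppf)Cl2 (cat.), AsPh3, Cs2CO3, DMF/THF/H2O, 50 °C, high dilution
Reagents that add atoms: none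
Why: 9-BBN adds anti-Markovnikov to the only monosubstituted alkene to give primary alkylborane 22; zerovalent palladium inserts into the C5–O bond of the vinylogous acyl phosphate, the base-activated borate transfers C6 to palladium, and reductive elimination forms the C5–C6 bond. The closest known reaction types are the B-alkyl Suzuki–Miyaura macrocyclisation of alkenyl halides or triflates and the B-alkyl Suzuki coupling of enol phosphates. The ten-membered carbocycle is closed by reductive elimination from an eleven-membered palladacycle, a macrocyclisation by C(sp3)–C(sp2) cross-coupling with the butenolide already in place. No stereocentre is formed; C8 and C9 are remote from the reacting atoms, and the C4=C5 (held by the lactone), 2Z and 1(10)E geometries are kept because oxidative addition and reductive elimination are stereoretentive. The step needs chemoselective hydroboration (the bulk of 9-BBN against the 1,2-disubstituted conjugated alkenes), ring closure over oligomerisation (high dilution, slow addition, the turn imposed by the Z alkene and the quaternary C9) and coupling over β-hydride elimination or hydrolysis (dppf, AsPh3, the base-tolerant phosphate). The temperature is held at or below 50 °C so that the triene does not electrocyclise.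

**Step 14**
Reactants: 23
Product: 25 (1(10)Z,2Z,4E,6S,7R)-10-(acetoxymethyl)-6-[2-(furan-3-yl)ethyl]-6,7-dimethylcyclodeca-1(10),2,4-triene-1-carboxylic acid, via potassium hydroxy carboxylate 24 (not isolated)
Conditions: KOH (1 equiv), THF/H2O, 0 °C → rt, evaporate; then Ac2O, DMAP (cat.), pyridine, 0 °C; work-up at pH 4
Reagents that add atoms: potassium hydroxide, [K+].[OH-]; acetic anhydride, CC(=O)OC(C)=O
Why: Saponification opens the butenolide to the (Z)-hydroxy carboxylate 24, whose primary allylic hydroxyl should be acetylated faster than the carboxylate is activated; the cis arrangement of CH2OAc and CO2H is inherited from the lactone.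

**Compound list**
1 | trimethyl(prop-1-yn-1-yl)silane | CC#C[Si](C)(C)C | starting material
2 | 3-(bromomethyl)furan | BrCc1ccoc1 | starting material
3 | [3-(trimethylsilyl)prop-2-yn-1-yl]lithium | [Li]CC#C[Si](C)(C)C | intermediate
4 | [4-(furan-3-yl)but-1-yn-1-yl]trimethylsilane | C[Si](C)(C)C#CCCc1ccoc1 | intermediate
5 | 3-(but-3-yn-1-yl)furan | C#CCCc1ccoc1 | intermediate
6 | 3-(trimethylsilyl)prop-2-ynal | O=CC#C[Si](C)(C)C | starting material
7 | [(1E)-4-(furan-3-yl)-2-methylbut-1-en-1-yl]dimethylalumane | C[Al](C)/C=C(\C)CCc1ccoc1 | intermediate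
8 | rac-(4E)-7-(furan-3-yl)-5-methyl-1-(trimethylsilyl)hept-4-en-1-yn-3-ol | C[Si](C)(C)C#CC(O)/C=C(\C)CCc1ccoc1 | intermediate
9 | (4E)-7-(furan-3-yl)-5-methyl-1-(trimethylsilyl)hept-4-en-1-yn-3-one | C[Si](C)(C)C#CC(=O)/C=C(\C)CCc1ccoc1 | intermediate
10 | (3R,4E)-7-(furan-3-yl)-5-methyl-1-(trimethylsilyl)hept-4-en-1-yn-3-ol | C[Si](C)(C)C#C[C@H](O)/C=C(\C)CCc1ccoc1 | intermediate
11 | allyl bromide (3-bromoprop-1-ene) | C=CCBr | starting material
12 | trimethyl[(3R,4E)-7-(furan-3-yl)-5-methyl-3-(prop-2-en-1-yloxy)hept-4-en-1-yn-1-yl]silane | C[Si](C)(C)C#C[C@H](OCC=C)/C=C(\C)CCc1ccoc1 | intermediate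
13 | trimethyl{(3R,4E)-7-(furan-3-yl)-5-methyl-3-[(1E)-prop-1-en-1-yloxy]hept-4-en-1-yn-1-yl}silane | C[Si](C)(C)C#C[C@H](O/C=C/C)/C=C(\C)CCc1ccoc1 | intermediate
14 | (2S,3R,4E)-3-[2-(furan-3-yl)ethyl]-2,3-dimethyl-7-(trimethylsilyl)hept-4-en-6-ynal | C[Si](C)(C)C#C/C=C/[C@@](C)(CCc1ccoc1)[C@H](C)C=O | intermediate
15 | trimethyl{(3E,5R,6R)-5-[2-(furan-3-yl)ethyl]-5,6-dimethylocta-3,7-dien-1-yn-1-yl}silane | C[Si](C)(C)C#C/C=C/[C@@](C)(CCc1ccoc1)[C@H](C)C=C | intermediate
16 | (3E,5R,6R)-5-[2-(furan-3-yl)ethyl]-5,6-dimethylocta-3,7-dien-1-yne | C#C/C=C/[C@@](C)(CCc1ccoc1)[C@H](C)C=C | intermediate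
17 | tetronic acid (4-hydroxyfuran-2(5H)-one) | OC1=CC(=O)OC1 | starting material
18 | 4-hydroxy-3-iodofuran-2(5H)-one | OC1=C(I)C(=O)OC1 | intermediate
19 | diethyl (4-iodo-5-oxo-2,5-dihydrofuran-3-yl) phosphate | CCOP(=O)(OCC)OC1=C(I)C(=O)OC1 | intermediate
20 | diethyl {4-[(3E,5R,6R)-5-[2-(furan-3-yl)ethyl]-5,6-dimethylocta-3,7-dien-1-yn-1-yl]-5-oxo-2,5-dihydrofuran-3-yl} phosphate | CCOP(=O)(OCC)OC1=C(C#C/C=C/[C@@](C)(CCc2ccoc2)[C@H](C)C=C)C(=O)OC1 | intermediate
21 | diethyl {4-[(1Z,3E,5R,6R)-5-[2-(furan-3-yl)ethyl]-5,6-dimethylocta-1,3,7-trien-1-yl]-5-oxo-2,5-dihydrofuran-3-yl} phosphate | CCOP(=O)(OCC)OC1=C(/C=C\C=C\[C@@](C)(CCc2ccoc2)[C@H](C)C=C)C(=O)OC1 | intermediate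
22 | diethyl {4-[(1Z,3E,5S,6R)-8-(9-borabicyclo[3.3.1]nonan-9-yl)-5-[2-(furan-3-yl)ethyl]-5,6-dimethylocta-1,3-dien-1-yl]-5-oxo-2,5-dihydrofuran-3-yl} phosphate | CCOP(=O)(OCC)OC1=C(/C=C\C=C\[C@@](C)(CCc2ccoc2)[C@H](C)CCB2C3CCCC2CCC3)C(=O)OC1 | intermediate
23 | (6R,7S,8E,10Z)-7-[2-(furan-3-yl)ethyl]-6,7-dimethyl-4,5,6,7-tetrahydrocyclodeca[c]furan-1(3H)-one (the butenolide in which the C4 carboxyl is lactonised onto the C5 CH2O group) | O=C1OCC2=C1/C=C\C=C\[C@@](C)(CCc1ccoc1)[C@H](C)CC2 | intermediate
24 | potassium (1(10)Z,2Z,4E,6S,7R)-6-[2-(furan-3-yl)ethyl]-10-(hydroxymethyl)-6,7-dimethylcyclodeca-1(10),2,4-triene-1-carboxylate | OC/C1=C(C(=O)[O-])/C=C\C=C\[C@@](C)(CCc2ccoc2)[C@H](C)CC1.[K+] | intermediate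
25 | (1(10)Z,2Z,4E,6S,7R)-10-(acetoxymethyl)-6-[2-(furan-3-yl)ethyl]-6,7-dimethylcyclodeca-1(10),2,4-triene-1-carboxylic acid | CC(=O)OC/C1=C(C(=O)O)/C=C\C=C\[C@@](C)(CCc2ccoc2)[C@H](C)CC1 | target

**Totals.** 14 steps in all; longest linear sequence 12 steps (steps 1–8 and 11–14), with steps 9 and 10 as a two-step side branch.

**Steps most likely to fail**

Step 13. Protodeboronation, β-hydride elimination, intermolecular coupling or base hydrolysis of the enol phosphate may outrun the slow medium-ring reductive elimination. The fallback replaces the base-activated borate by a base-free organozinc. Setting out from 21, hydroboration with 9-BBN as before and oxidation of the borane 22 with anhydrous Me3NO would give the primary alcohol F1. I2, PPh3 and imidazole would convert it into the primary iodide F2. Zinc insertion (Zn dust, LiCl, THF) would give the alkylzinc iodide F3, which would be cyclised under high dilution with Pd(dppf)Cl2 as catalyst (intramolecular Negishi coupling). This comes back to the route at 23.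

Step 14. Acylation of the carboxylate to a mixed anhydride followed by capture by the neighbouring hydroxyl may re-close the lactone faster than the hydroxyl is acetylated. The fallback masks the carboxyl first. Setting out from 24, silylation of the potassium carboxylate with iPr3SiCl (1 equiv, DMF, 0 °C) would give the triisopropylsilyl hydroxy ester F4. Acetylation (Ac2O, DMAP, pyridine) would give the triisopropylsilyl acetoxy ester F5. Buffered HF·pyridine in THF would cleave the silyl ester, coming back to the route at 25.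

Step 7. A competing [3,3] shift through the propargyl arm, a boat transition state at 80 °C, or inhibition of the iridium catalyst by the enyne may erode regio- and stereocontrol. The fallback is an ester enolate Claisen rearrangement at low temperature. Setting out from 10, acylation with propanoyl chloride and pyridine would give the propanoate F6. LiN(iPr)2 in THF/DMPU with Me3SiCl at −78 °C would give the (Z)-silyl ketene acetal F7, which on warming would rearrange (Ireland–Claisen) through the same chair, with the methyl again equatorial, to the trimethylsilyl ester F8. Aqueous work-up would give the acid F9, and LiAlH4 would reduce it to the primary alcohol F10. Dess–Martin oxidation would come back to the route at 14.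

**Further compounds**
F1 | step 13 | diethyl {4-[(1Z,3E,5S,6R)-5-[2-(furan-3-yl)ethyl]-8-hydroxy-5,6-dimethylocta-1,3-dien-1-yl]-5-oxo-2,5-dihydrofuran-3-yl} phosphate | CCOP(=O)(OCC)OC1=C(/C=C\C=C\[C@@](C)(CCc2ccoc2)[C@H](C)CCO)C(=O)OC1
F2 | step 13 | diethyl {4-[(1Z,3E,5S,6R)-5-[2-(furan-3-yl)ethyl]-8-iodo-5,6-dimethylocta-1,3-dien-1-yl]-5-oxo-2,5-dihydrofuran-3-yl} phosphate | CCOP(=O)(OCC)OC1=C(/C=C\C=C\[C@@](C)(CCc2ccoc2)[C@H](C)CCI)C(=O)OC1
F3 | step 13 | {(3R,4S,5E,7Z)-8-[4-(diethoxyphosphoryloxy)-2-oxo-2,5-dihydrofuran-3-yl]-4-[2-(furan-3-yl)ethyl]-3,4-dimethylocta-5,7-dien-1-yl}zinc iodide | CCOP(=O)(OCC)OC1=C(/C=C\C=C\[C@@](C)(CCc2ccoc2)[C@H](C)CC[Zn]I)C(=O)OC1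
F4 | step 14 | tri(propan-2-yl)silyl (1(10)Z,2Z,4E,6S,7R)-6-[2-(furan-3-yl)ethyl]-10-(hydroxymethyl)-6,7-dimethylcyclodeca-1(10),2,4-triene-1-carboxylate | OC/C1=C(C(=O)O[Si](C(C)C)(C(C)C)C(C)C)/C=C\C=C\[C@@](C)(CCc2ccoc2)[C@H](C)CC1
F5 | step 14 | tri(propan-2-yl)silyl (1(10)Z,2Z,4E,6S,7R)-10-(acetoxymethyl)-6-[2-(furan-3-yl)ethyl]-6,7-dimethylcyclodeca-1(10),2,4-triene-1-carboxylate | CC(=O)OC/C1=C(C(=O)O[Si](C(C)C)(C(C)C)C(C)C)/C=C\C=C\[C@@](C)(CCc2ccoc2)[C@H](C)CC1
F6 | step 7 | (3R,4E)-7-(furan-3-yl)-5-methyl-1-(trimethylsilyl)hept-4-en-1-yn-3-yl propanoate | C[Si](C)(C)C#C[C@H](OC(=O)CC)/C=C(\C)CCc1ccoc1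
F7 | step 7 | (Z)-O-trimethylsilyl ketene acetal of F6 | C[Si](C)(C)C#C[C@H](O/C(O[Si](C)(C)C)=C/C)/C=C(\C)CCc1ccoc1
F8 | step 7 | trimethylsilyl (2S,3R,4E)-3-[2-(furan-3-yl)ethyl]-2,3-dimethyl-7-(trimethylsilyl)hept-4-en-6-ynoate | C[Si](C)(C)C#C/C=C/[C@@](C)(CCc1ccoc1)[C@H](C)C(=O)O[Si](C)(C)C
F9 | step 7 | (2S,3R,4E)-3-[2-(furan-3-yl)ethyl]-2,3-dimethyl-7-(trimethylsilyl)hept-4-en-6-ynoic acid | C[Si](C)(C)C#C/C=C/[C@@](C)(CCc1ccoc1)[C@H](C)C(=O)O
F10 | step 7 | (2S,3R,4E)-3-[2-(furan-3-yl)ethyl]-2,3-dimethyl-7-(trimethylsilyl)hept-4-en-6-yn-1-ol | C[Si](C)(C)C#C/C=C/[C@@](C)(CCc1ccoc1)[C@H](C)CO
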